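Take a one-step world: solid substrate turns into target at a steady pace, and one number sums up a run.

| flask | solid substrate | gas phase | remark | time |
|---|---|---|---|---|
| maple | 0.95 M | 200 mM (held) | run made earlier |  |
| larch | 1.4 M | 200 mM (held) | run made earlier |  |
| flask | 1.9 M | 200 mM (held) |  | 6.0 min |

| run | time / min | target / % | solid substrate / % |
|---|---|---|---|
| maple | 0.667 | 15 | 83 |
| maple | 1.33 | 25 | 66 |
| maple | 2.00 | 42 | 52 |
| maple | 3.00 | 62 | 23 |
| maple | 4.00 | 86 | 0 |
| maple | 5.00 | 84 | 2 |
| larch | 0.250 | 2 | 94 |
| larch | 0.667 | 10 | 86 |
| larch | 1.33 | 18 | 77 |
| larch | 2.00 | 31 | 67 |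
| larch | 3.00 | 42 | 51 |
| larch | 4.00 | 58 | 34 |
| larch | 5.00 | 71 | 14 |

(each reading ± 1.5 percentage points)

- as a solid, counted per litre of solution: solid substrate
- at the start none of the gas phase is in solution
- at the start none of the solid substrate is in solution

- the target standing at 6.0 min, as a percentage of the solid substrate charged
- concentration of dissolved gas in solution at 6.0 min, in percent of saturation

By 3.00 min, maple has made target at a mean 0.196 M min⁻¹. By 5.00 min, larch has made it at 0.199 M min⁻¹, although larch holds more solid substrate. Their average, 0.198 M min⁻¹, is the mean target rate w, the target made per litre and minute while solid remains. Replacing the curve by this mean is tested on larch at 3.00 min, which already gives 0.196 M min⁻¹. Solid substrate falls in the same way, at a mean s of 0.242 M min⁻¹.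

The flask can be reckoned in two ways. The rate way gives w times 6.0 min over the 1.9 M charged, or 62.4 %. The ending way takes the level of target read in maple at 4.00 min and 5.00 min, where its solid substrate reads 0 % and 2 %: a mean of 85.0 % of the charge. They part by 23 percentage points, and the ending way is the one that cheats. At s, this reckoning has the flask use 1.45 M by 6.0 min, less than its charge, so by the estimate about 23.6 % of the solid substrate remains at that time, and the level read in maple does not yet apply. No reading touches the dissolved gas, so this reckoning gives no figure for it.

The forecast says 63 % (58 % to 68 %) of target and 15 % (2 % to 60 %) of saturation, with the remark that “Gas-limited behaviour favours the low value”.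

The flask gives 63.9 % of target, with dissolved gas at 99.2 % of saturation. With half or twice the coefficient of gas transfer, the target stands at 63.8 % and 64.0 %.

    gas phase ⇌ dissolved gas, rate k1*(csat - [dissolved gas]) (kL = 2.30 s⁻¹)
    solid substrate ⇌ starting material, rate k2*(cs2 - [starting material]) while solid is left; crystals form when [starting material] > cs2 (solubility = 1.90 M, k = 0.00210 s⁻¹)
    starting material → side product (k = 0.0280 s⁻¹)
    dissolved gas ⇌ dormant form (K = 30.0, k = 0.00160 s⁻¹)
    starting material + dissolved gas → target (k = 0.910 L mol⁻¹ s⁻¹)

With 0.76 M of solid substrate, w over 6.0 min asks for 156 % of the charge, more than it holds. In that neighbour flask the solid substrate, the limiting reagent, is down to 0 % at 6.0 min, and the target stands at 86.6 %.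

The numbers in the tables come from a simulation with constants of no real substance, noise included.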